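**Retrosynthetic overview**

1. The target is the 1-O-acetyl-2-O-acyl-sn-glycerol of (13R)-ent-labd-8-en-15-oic acid (labdane numbering: ring A = C1–C5 + C10, ring B = C5–C10, side chain C11–C15). The last disconnections are O-benzyl hydrogenolysis and the C15 ester bond to (S)-1-O-acetyl-3-O-benzylglycerol.
2. C9–C11 is cut next: sp2–sp3 Negishi coupling of the C9 enol triflate of the bicyclic 8-methyl-9-ketone with a C11–C15 alkylzinc reagent made from methyl hydrogen (R)-3-methylglutarate, which supplies C13.
3. The decalone is traced back to a cis-fused ene-dione by removing the C6 carbonyl and the C2=C3 and C7=C8 double bonds and by epimerising C5. Ring B is never closed: it is the ring of 2,6-dimethyl-1,4-benzoquinone.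
4. Ring A (C10, C1, C2, C3, C4, C5) is the only ring formed and the last ring-forming event of the skeleton: a catalytic enantioselective [4+2] cycloaddition of the quinone C5=C10 bond with 4-methylpenta-1,3-diene (C1–C4 with both C4 methyls).
5. Enabling feature: ring A is a six-membered ring with an unsubstituted C2–C3 edge (cyclohexene retron), fused at C5–C10 to a ring B in which C9 is flanked by the methyl-bearing carbons C8 and C10 and C6 lies para to C9. This is the 2,6-dimethylbenzoquinone pattern; the C6 carbonyl is a removable activator that steers regiochemistry and lets C5 be equilibrated.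

Key step: step 1

Remark: the C2 methyl configuration written for 5, 6 and 7 (labdane C8) is the equatorial epimer expected under equilibration; it has no bearing on the outcome because this centre becomes sp2 in 8.
Remark: 9 and 15 are taken as commercial single enantiomers (9 is otherwise available by esterase desymmetrisation of dimethyl 3-methylglutarate).

**Step 1**
Reactants: 1 2,6-dimethyl-1,4-benzoquinone; 2 4-methylpenta-1,3-diene
Product: 3 cis-fused adduct (4aS,8aR)-2,5,5,8a-tetramethyl-4a,5,8,8a-tetrahydronaphthalene-1,4-dione
Conditions: (S)-o-tolyl-CBS-oxazaborolidine (20 mol %), Tf2NH (18 mol %), CH2Cl2, −78 → −40 °C, 2 (3 equiv) added slowly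
Reagents that add atoms: none
Why: Diels–Alder reaction: the protonated oxazaborolidine binds the C4 carbonyl oxygen of 1 (labdane C6, the unhindered carbonyl) through the lone pair syn to the neighbouring vinylic C–H, which lowers the LUMO of that C=C bond (labdane C5=C10) and places its larger coefficient on the methyl-bearing β-carbon, and the diene adds in a concerted, asynchronous [4+2] cycloaddition. The closest known reaction type is the catalytic enantioselective cycloaddition of 1,4-benzoquinones with acyclic 1,3-dienes under chiral oxazaborolidinium catalysis. Ring A is closed as a six-membered ring by suprafacial–suprafacial formation of the two σ-bonds C10–C1 and C5–C4 in one operation, which also installs the C4 gem-dimethyl group. The quaternary centre C10 (8aR) is set by the catalyst, whose gem-diphenyl unit shields one face of the bound quinone so that the diene adds to the open face (the S catalyst is selected from the accepted pretransition-state model and its mirror image would give the antipode), while C5 (4aS) is cis to the angular methyl as a consequence of suprafacial addition and is corrected in step 2. The step needs regioselectivity (diene CH2 terminus to C10, CMe2 terminus to C5), mono-addition and facial selectivity: the first is secured by the ortho rule for 1-substituted dienes together with avoidance of a bond between two fully substituted carbons, the second by the much lower dienophilicity of the ene-dione product, and the third by the catalyst alone, since the two C=C bonds of 1 are symmetry-equivalent.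

**Step 2**
Reactants: 3 cis-fused adduct (4aS,8aR)-2,5,5,8a-tetramethyl-4a,5,8,8a-tetrahydronaphthalene-1,4-dione
Product: 5 (2S,4aR,8aR)-2,5,5,8a-tetramethyloctahydronaphthalene-1,4-dione (trans-fused), via cis-fused saturated dione 4 (not isolated)
Conditions: H2 (1 atm), Pd/C (10 %), MeOH, rt; filter; NaOMe (0.3 equiv), MeOH, rt → 60 °C
Reagents that add atoms: none
Why: Heterogeneous hydrogenation saturates the ene-dione C=C bond and the ring A cis-alkene without touching the ketones, and methoxide then equilibrates both enolisable centres (base-mediated epimerisation), so that C4a (labdane C5, α to the C4 carbonyl) should settle in the trans-fused chair–chair decalin under thermodynamic control (kinetic axial protonation of the enolate anti to the angular methyl leads to the same isomer) and the C2 methyl goes equatorial.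

**Step 3**
Reactants: 5 (2S,4aR,8aR)-2,5,5,8a-tetramethyloctahydronaphthalene-1,4-dione
Product: 6 C4 mono-(p-toluenesulfonyl)hydrazone of dione 5
Conditions: TsNHNH2 (1.0 equiv), EtOH, rt
Reagents that add atoms: p-toluenesulfonyl hydrazide, Cc1ccc(cc1)S(=O)(=O)NN
Why: Tosylhydrazone condensation should be site-selective because the C1 carbonyl is a 2,2,6-trisubstituted cyclohexanone flanked by the quaternary carbon and the methyl-bearing carbon whereas the C4 carbonyl has a free CH2 neighbour, so one equivalent of reagent at room temperature should condense at C4 only; no stereocentre is created.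

**Step 4**
Reactants: 6 C4 mono-(p-toluenesulfonyl)hydrazone of dione 5
Product: 7 (2S,4aR,8aR)-2,5,5,8a-tetramethyloctahydronaphthalen-1(2H)-one
Conditions: catecholborane (1.5 equiv), CHCl3, 0 °C; then NaOAc·3H2O, reflux
Reagents that add atoms: none
Why: Kabalka-type reductive deoxygenation of a tosylhydrazone: catecholborane delivers hydride to C=N, acetate triggers loss of sulfinate, and the resulting diazene loses N2 to leave the CH2 group, while the hindered C1 ketone is reduced far more slowly by catecholborane at 0 °C and no stereocentre is formed or touched.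

**Step 5**
Reactants: 7 (2S,4aR,8aR)-2,5,5,8a-tetramethyloctahydronaphthalen-1(2H)-one
Product: 8 (4aR,8aR)-2,5,5,8a-tetramethyl-3,4,4a,5,6,7,8,8a-octahydronaphthalen-1-yl trifluoromethanesulfonate
Conditions: KN(SiMe3)2, THF, −78 → 0 °C; PhNTf2, −78 °C → rt
Reagents that add atoms: N-phenylbis(trifluoromethanesulfonimide), O=S(=O)(N(c1ccccc1)S(=O)(=O)C(F)(F)F)C(F)(F)F
Why: The only enolisable position of 7 is C2 (C8a is quaternary), so deprotonation of the axial C2–H and O-sulfonylation of the enolate (regiodefined enol triflate formation) can give only the tetrasubstituted enol triflate that fixes the later C8=C9 alkene, erasing the C2 stereocentre.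

**Step 6**
Reactants: 9 methyl hydrogen (R)-3-methylglutarate
Product: 10 methyl (R)-5-hydroxy-3-methylpentanoate
Conditions: BH3·SMe2, THF, −10 → 0 °C; MeOH quench; used directly
Reagents that add atoms: none
Why: Borane reduces a carboxylic acid through its acyloxyborane much faster than an ester (chemoselective borane reduction), so only the acid terminus is reduced and the C3 stereocentre, which is not enolised under these conditions, is retained.

**Step 7**
Reactants: 10 methyl (R)-5-hydroxy-3-methylpentanoate
Product: 11 methyl (S)-5-iodo-3-methylpentanoate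
Conditions: I2, PPh3, imidazole, CH2Cl2, 0 °C → rt
Reagents that add atoms: iodine, II
Why: Appel-type iodination converts the primary alcohol into the iodide by SN2 displacement of the alkoxyphosphonium ion at a non-stereogenic carbon, so the stereocentre is untouched and the descriptor changes from R to S only through the CIP priority of iodine.

**Step 8**
Reactants: 11 methyl (S)-5-iodo-3-methylpentanoate; 8 (4aR,8aR)-2,5,5,8a-tetramethyl-3,4,4a,5,6,7,8,8a-octahydronaphthalen-1-yl trifluoromethanesulfonate
Product: 13 methyl (3R)-3-methyl-5-[(4aR,8aR)-2,5,5,8a-tetramethyl-3,4,4a,5,6,7,8,8a-octahydronaphthalen-1-yl]pentanoate, via alkylzinc iodide 12 (not isolated)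
Conditions: Zn dust (activated with BrCH2CH2Br and Me3SiCl), DMA, 40 °C; then 8, Pd(OAc)2 (5 mol %), SPhos (10 mol %), THF/DMA, 60 °C
Reagents that add atoms: zinc dust, [Zn] (held only in intermediate 12)
Why: Direct zinc insertion into the primary C–I bond gives an ester-tolerant alkylzinc iodide, which undergoes Negishi sp3–sp2 cross-coupling (oxidative addition of zerovalent palladium to the enol triflate, transmetalation, and reductive elimination that outruns β-hydride elimination with the bulky biarylphosphine) to form C9–C11 with the tetrasubstituted alkene position dictated by the triflate; no stereocentre is affected.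

**Step 9**
Reactants: 13 methyl (3R)-3-methyl-5-[(4aR,8aR)-2,5,5,8a-tetramethyl-3,4,4a,5,6,7,8,8a-octahydronaphthalen-1-yl]pentanoate
Product: 14 (3R)-3-methyl-5-[(4aR,8aR)-2,5,5,8a-tetramethyl-3,4,4a,5,6,7,8,8a-octahydronaphthalen-1-yl]pentanoic acid
Conditions: LiOH, THF/MeOH/H2O, rt; then aq. HCl to pH 3
Reagents that add atoms: lithium hydroxide, [Li+].[OH-]
Why: Saponification of the unhindered methyl ester (acyl–oxygen ester hydrolysis) frees the acid, and the C13 stereocentre is β to the carbonyl and cannot epimerise.

**Step 10**
Reactants: 15 (R)-3-(benzyloxy)propane-1,2-diol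
Product: 16 (S)-3-(benzyloxy)-2-hydroxypropyl acetate
Conditions: AcCl (1.05 equiv), 2,4,6-collidine, CH2Cl2, −78 °C; used promptly
Reagents that add atoms: acetyl chloride, CC(=O)Cl
Why: Acetyl chloride with the hindered base collidine at low temperature acylates the primary hydroxyl far faster than the secondary one (regioselective monoacylation of a 1,2-diol), and the stereocentre is not involved.

**Step 11**
Reactants: 14 (3R)-3-methyl-5-[(4aR,8aR)-2,5,5,8a-tetramethyl-3,4,4a,5,6,7,8,8a-octahydronaphthalen-1-yl]pentanoic acid; 16 (S)-3-(benzyloxy)-2-hydroxypropyl acetate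
Product: 17 (2S)-1-acetoxy-3-(benzyloxy)propan-2-yl (3R)-3-methyl-5-[(4aR,8aR)-2,5,5,8a-tetramethyl-3,4,4a,5,6,7,8,8a-octahydronaphthalen-1-yl]pentanoate
Conditions: EDC·HCl, DMAP (0.2 equiv), CH2Cl2, 0 °C → rt
Reagents that add atoms: none
Why: Steglich esterification (carbodiimide activation, DMAP acyl transfer) acylates the secondary hydroxyl without breaking its C–O bond, so the glycerol centre keeps its configuration and the remote C13 centre is unaffected.

**Step 12**
Reactants: 17 (2S)-1-acetoxy-3-(benzyloxy)propan-2-yl (3R)-3-methyl-5-[(4aR,8aR)-2,5,5,8a-tetramethyl-3,4,4a,5,6,7,8,8a-octahydronaphthalen-1-yl]pentanoate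
Product: 18 (2S)-1-acetoxy-3-hydroxypropan-2-yl (3R)-3-methyl-5-[(4aR,8aR)-2,5,5,8a-tetramethyl-3,4,4a,5,6,7,8,8a-octahydronaphthalen-1-yl]pentanoate (CNP0216082.1)
Conditions: H2 (1 atm), Pd/C (10 %), EtOAc, rt; rapid chromatography on boric-acid-treated silica
Reagents that add atoms: none
Why: Hydrogenolysis of the benzyl ether under neutral conditions frees the primary hydroxyl without base- or acid-induced acyl migration, the tetrasubstituted C8=C9 alkene flanked by the quaternary C10 should be inert to hydrogenation under these mild conditions, and no stereocentre changes.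

**Compound list**

1 | 2,6-dimethyl-1,4-benzoquinone | CC1=CC(=O)C=C(C)C1=O | starting material
2 | 4-methylpenta-1,3-diene | C=CC=C(C)C | starting material
3 | (4aS,8aR)-2,5,5,8a-tetramethyl-4a,5,8,8a-tetrahydronaphthalene-1,4-dione (cis-fused adduct) | O=C1C(C)=CC(=O)[C@H]2C(C)(C)C=CC[C@@]12C | intermediate
4 | (4aS,8aR)-2,5,5,8a-tetramethyloctahydronaphthalene-1,4-dione (cis-fused, C2 epimers, formed in situ) | O=C1C(C)CC(=O)[C@H]2C(C)(C)CCC[C@@]12C | intermediate
5 | (2S,4aR,8aR)-2,5,5,8a-tetramethyloctahydronaphthalene-1,4-dione (trans-fused) | O=C1[C@@H](C)CC(=O)[C@@H]2C(C)(C)CCC[C@@]12C | intermediate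
6 | C4 mono-(p-toluenesulfonyl)hydrazone of dione 5 (hydrazone at the carbonyl remote from the quaternary carbon) | O=C1[C@@H](C)CC(=NNS(=O)(=O)c3ccc(C)cc3)[C@@H]2C(C)(C)CCC[C@@]12C | intermediate
7 | (2S,4aR,8aR)-2,5,5,8a-tetramethyloctahydronaphthalen-1(2H)-one | O=C1[C@@H](C)CC[C@@H]2C(C)(C)CCC[C@@]12C | intermediate
8 | (4aR,8aR)-2,5,5,8a-tetramethyl-3,4,4a,5,6,7,8,8a-octahydronaphthalen-1-yl trifluoromethanesulfonate | O=S(=O)(OC1=C(C)CC[C@@H]2C(C)(C)CCC[C@@]12C)C(F)(F)F | intermediate
9 | methyl hydrogen (R)-3-methylglutarate [(R)-5-methoxy-3-methyl-5-oxopentanoic acid] | COC(=O)C[C@H](C)CC(=O)O | starting material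
10 | methyl (R)-5-hydroxy-3-methylpentanoate | COC(=O)C[C@H](C)CCO | intermediate
11 | methyl (S)-5-iodo-3-methylpentanoate | COC(=O)C[C@H](C)CCI | intermediate
12 | [(S)-5-methoxy-3-methyl-5-oxopentyl]zinc iodide (formed in situ) | COC(=O)C[C@H](C)CC[Zn]I | intermediate
13 | methyl (3R)-3-methyl-5-[(4aR,8aR)-2,5,5,8a-tetramethyl-3,4,4a,5,6,7,8,8a-octahydronaphthalen-1-yl]pentanoate | COC(=O)C[C@H](C)CCC1=C(C)CC[C@@H]2C(C)(C)CCC[C@@]12C | intermediate
14 | (3R)-3-methyl-5-[(4aR,8aR)-2,5,5,8a-tetramethyl-3,4,4a,5,6,7,8,8a-octahydronaphthalen-1-yl]pentanoic acid | OC(=O)C[C@H](C)CCC1=C(C)CC[C@@H]2C(C)(C)CCC[C@@]12C | intermediate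
15 | (R)-3-(benzyloxy)propane-1,2-diol (3-O-benzyl-sn-glycerol) | OC[C@H](COCc1ccccc1)O | starting material
16 | (S)-3-(benzyloxy)-2-hydroxypropyl acetate | CC(=O)OC[C@H](COCc1ccccc1)O | intermediate
17 | (2S)-1-acetoxy-3-(benzyloxy)propan-2-yl (3R)-3-methyl-5-[(4aR,8aR)-2,5,5,8a-tetramethyl-3,4,4a,5,6,7,8,8a-octahydronaphthalen-1-yl]pentanoate | CC(=O)OC[C@H](COCc1ccccc1)OC(=O)C[C@H](C)CCC1=C(C)CC[C@@H]2C(C)(C)CCC[C@@]12C | intermediate
18 | (2S)-1-acetoxy-3-hydroxypropan-2-yl (3R)-3-methyl-5-[(4aR,8aR)-2,5,5,8a-tetramethyl-3,4,4a,5,6,7,8,8a-octahydronaphthalen-1-yl]pentanoate | CC(=O)OC[C@H](CO)OC(=O)C[C@H](C)CCC1=C(C)CC[C@@H]2C(C)(C)CCC[C@@]12C | target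

**Step count and risks**

Total step count: 12.
Longest linear sequence: 9 steps (steps 1, 2, 3, 4, 5, 8, 9, 11, 12; from 1 and 2 to 18).

The three steps most likely to fail:

Step 1. The cycloaddition may be sluggish because the Z-methyl group of the diene disfavours the s-cis conformer, the diene may oligomerise under the strongly acidic catalyst, or facial discrimination may be insufficient. The fallback separates ring formation from enantiocontrol. It sets out from 1 and 2, which are combined without catalyst under high pressure (CH2Cl2, 10–12 kbar, rt) or heat (toluene, sealed tube, 110 °C) to give the racemic cis adduct F1. Hydrogenation and methoxide equilibration as in step 2 give, through the racemic cis-fused saturated dione F2, the racemic trans-fused dione F3. An enzymatic kinetic resolution with an NADPH-dependent ketoreductase (isopropanol for cofactor recycling, buffer, 30 °C), selected from a panel to reduce the unhindered C4 carbonyl of the (2R,4aS,8aS) antipode, converts that enantiomer into the hydroxy ketone F4 and leaves the wanted enantiomer untouched. The fallback comes back to the route at compound 5.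

Step 3. Site discrimination between the two carbonyls may be incomplete, so that condensation also occurs at C1 or twice. The fallback differentiates the carbonyls by kinetic enolisation instead of carbonyl addition. It sets out from 5: LiN(iPr)2 (1.05 equiv, THF, −78 °C) removes a proton from the only unhindered α-CH2 (C3), and PhNTf2 traps the enolate as the C4 enol triflate F5. Formate reduction (Pd(OAc)2, PPh3, HCO2H, Bu3N, DMF, 60 °C) gives the alkenyl ketone F6, and hydrogenation over Pd/C in EtOAc saturates the C3=C4 bond. The fallback comes back to the route at compound 7.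

Step 8. Oxidative addition and transmetalation at the tetrasubstituted enol triflate next to the quaternary carbon may be slow, so that protodezincation or β-hydride elimination of the alkyl partner takes over. The fallback uses the iron-catalysed coupling of an alkyl Grignard reagent with an enol triflate, which is known to tolerate hindered triflates, and carries C15 at the alcohol oxidation level. It sets out from 11 (and uses 8): iBu2AlH (CH2Cl2, −78 °C) reduces the ester to (S)-5-iodo-3-methylpentan-1-ol F7, and tert-butyldimethylsilyl chloride with imidazole gives the silyl ether F8. Magnesium in Et2O gives the Grignard reagent F9, which is coupled with 8 (Fe(acac)3 5 mol %, THF/NMP, −30 °C) to the silyl ether F10. Bu4NF in THF frees the primary alcohol F11, and oxidation with TEMPO and PhI(OAc)2 in MeCN/H2O gives the acid. The fallback comes back to the route at compound 14.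

**Further compounds**

F1 | step 1 | racemic cis-fused adduct rac-(4aS,8aR)-2,5,5,8a-tetramethyl-4a,5,8,8a-tetrahydronaphthalene-1,4-dione | O=C1C(C)=CC(=O)[C@H]2C(C)(C)C=CC[C@@]12C.O=C1C(C)=CC(=O)[C@@H]2C(C)(C)C=CC[C@]12C
F2 | step 1 | racemic cis-fused saturated dione rac-(4aS,8aR)-2,5,5,8a-tetramethyloctahydronaphthalene-1,4-dione (C2 epimers) | O=C1C(C)CC(=O)[C@H]2C(C)(C)CCC[C@@]12C.O=C1C(C)CC(=O)[C@@H]2C(C)(C)CCC[C@]12C
F3 | step 1 | racemic trans-fused dione rac-(2S,4aR,8aR)-2,5,5,8a-tetramethyloctahydronaphthalene-1,4-dione | O=C1[C@@H](C)CC(=O)[C@@H]2C(C)(C)CCC[C@@]12C.O=C1[C@H](C)CC(=O)[C@H]2C(C)(C)CCC[C@]12C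
F4 | step 1 | (2R,4aS,8aS)-4-hydroxy-2,5,5,8a-tetramethyloctahydronaphthalen-1(2H)-one (reduced antipode, carbinol configuration set by the enzyme) | O=C1[C@H](C)CC(O)[C@H]2C(C)(C)CCC[C@]12C
F5 | step 3 | (2S,4aR,8aR)-2,5,5,8a-tetramethyl-1-oxo-1,2,4a,5,6,7,8,8a-octahydronaphthalen-4-yl trifluoromethanesulfonate | O=C1[C@@H](C)C=C(OS(=O)(=O)C(F)(F)F)[C@@H]2C(C)(C)CCC[C@@]12C
F6 | step 3 | (2S,4aR,8aR)-2,5,5,8a-tetramethyl-4a,5,6,7,8,8a-hexahydronaphthalen-1(2H)-one | O=C1[C@@H](C)C=C[C@@H]2C(C)(C)CCC[C@@]12C
F7 | step 8 | (S)-5-iodo-3-methylpentan-1-ol | OCC[C@H](C)CCI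
F8 | step 8 | tert-butyl{[(S)-5-iodo-3-methylpentyl]oxy}dimethylsilane | CC(C)(C)[Si](C)(C)OCC[C@H](C)CCI
F9 | step 8 | {(S)-5-[(tert-butyldimethylsilyl)oxy]-3-methylpentyl}magnesium iodide | CC(C)(C)[Si](C)(C)OCC[C@H](C)CC[Mg]I
F10 | step 8 | tert-butyldimethyl{[(3R)-3-methyl-5-[(4aR,8aR)-2,5,5,8a-tetramethyl-3,4,4a,5,6,7,8,8a-octahydronaphthalen-1-yl]pentyl]oxy}silane | CC(C)(C)[Si](C)(C)OCC[C@H](C)CCC1=C(C)CC[C@@H]2C(C)(C)CCC[C@@]12C
F11 | step 8 | (3R)-3-methyl-5-[(4aR,8aR)-2,5,5,8a-tetramethyl-3,4,4a,5,6,7,8,8a-octahydronaphthalen-1-yl]pentan-1-ol | OCC[C@H](C)CCC1=C(C)CC[C@@H]2C(C)(C)CCC[C@@]12C
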